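Start from 94.7%: that share of its J is what the north-east run still holds at 40.0 min, while the west run, charged lower, keeps 99.0% at 40.0 min. Read this as a reversible polymerization with a floor of J (the equilibrium monomer concentration) near 0.379 M.

| setting | west | north-east | north-west | flask |
|---|---|---|---|---|
| J | 0.27 M | 0.40 M | 0.53 M | 0.53 M |
| G | 5 mol% | 5 mol% | 5 mol% | 5 mol% |
| D | 7.1 mM | 7.1 mM | 14 mM | 7.1 mM |
| remark | run made earlier | run made earlier | run made earlier |  |
| time |  |  |  | 30 min |

| run | time / min | Q / % | J / % |
|---|---|---|---|
| west | 2.50 | 0.2 | 99.1 |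
| west | 8.00 | 0.6 | 101.1 |
| west | 12.0 | 0 | 99.8 |
| west | 20.0 | 0 | 99.3 |
| west | 30.0 | 0 | 99.7 |
| west | 40.0 | 0.9 | 99.0 |
| north-east | 3.00 | 3.5 | 96.0 |
| north-east | 5.00 | 4.0 | 95.7 |
| north-east | 8.00 | 4.2 | 95.7 |
| north-east | 12.0 | 4.2 | 95.4 |
| north-east | 20.0 | 4.4 | 95.0 |
| north-east | 40.0 | 5.3 | 94.7 |
| north-west | 3.00 | 12.5 | 86.9 |
| north-west | 5.00 | 13.3 | 86.2 |
| north-west | 10.0 | 17.1 | 83.9 |
| north-west | 20.0 | 17.8 | 82.5 |
| north-west | 40.0 | 19.4 | 80.1 |

(standard deviation of a reading: 0.5 percentage points)

1. average number of monomer units in a chain (chains begun, living or dead) at 30 min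
2. part of the J that has reacted at 30 min

- the average divides the monomer in chains by the number of chains begun, living and dead together
- the earlier runs do not show the number of chains; that part of a forecast is a guess

1. Take the ceiling share, one minus floor over charge, the most of the charge that can stand as Q: 28.5% for the flask.
2. Assume each D removes one G and each remaining G begins a chain. The chain share of the J charged is then 3.66% in the flask and 2.36% in the north-west run, a ratio of 1.55.
3. Assume ends die in pairs, so that progress follows ends times time. By this estimate the flask should reach at 25.8 min the 19.4% read in the north-west run at 40.0 min.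
4. Extend at that run's last pace per doubling of time: c is 19.8%, under the ceiling.
5. Divide by the chain share: dp is 5.40.
6. Test the weak link, step 2, which no reading shows: with D removing no G, dp falls to 3.95. Commit to step 2.

The forecast, c 25% and dp 6, stands above my numbers, on its ground that “Halving D should leave more active chains”.

The flask gives c 20.6% and dp 5.64.

    J + G → X + Q (k = 0.150 L mol⁻¹ s⁻¹)
    2 X → E (k = 1.20 L mol⁻¹ s⁻¹)
    G + D → L (k = 140 L mol⁻¹ s⁻¹)
    Q + X → J + X, rate k4*[X] as long as [Q] is above zero (k = 0.220 s⁻¹)
    J + X → Q + X, rate k5*[X]*[J] (k = 0.580 L mol⁻¹ s⁻¹)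

The flask's c is 72.3% of its ceiling. Now reckon the neighbour flask charged with 2.1 M of J: its ceiling is 82.0%, higher than the flask's, and its chain share is 4.66%. It reaches c 65.7%, which is 80.1% of that ceiling. Divided by the chain share, this gives 14.1, and the neighbour flask shows dp 14.1.

(The data were generated by integration for substances that don't exist; noise was put on by code.)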